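The target is a CH2-bridged pair of hexasubstituted phloroglucinol rings: ring A (OMe, Me, OH, Ac, OH, CH2) and ring B (C1' CH2, C2' OH, C3' isopentyl, C4' OH, C5' isobutyryl, C6' OH). It has no stereocentre, so no stereocontrol is needed.
Retrosynthetic cuts, in order: the C5'–acyl bond (Fries shift), then C3'–C4' and C1'–C2' of ring B (benzannulation), then the four-membered ring (alkylketene + ethoxyacetylene), and last the aryl–CH2CH2 bond at ring A (acrylic acid).
Enabling feature: C3' carries the isopentyl chain and lies between the oxygenated carbons C2' and C4'. C2'–C3' therefore map onto a siloxyalkyne (O on C2', chain on C3'). C4'–C5'–C6'–C1' map onto a 3-alkoxycyclobutenone (C1 = C4', C4 = C5', C3 = C6', C2 = C1' bearing the ring A benzyl group).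
Forward: ring A is bought as 2,4,6-trihydroxytoluene and fully substituted, and its propanoic acid side chain is turned into the cyclobutenone. Ring B is then built on it from open-chain carbons, and C5' acylation and deprotection finish the route.
Every protected phenol except the TIPS ether is a benzyl ether. The last step is therefore a neutral hydrogenolysis that spares the ring A methyl ether and the CH2 bridge.

Key step: step 10

Remark on the chemistry: the enol ether oxygen of the cyclobutenone is carried as benzyl, because an ethyl ether at C6' would need BCl3 at the end and that would endanger the ring A methyl ether. Dione 13 is drawn as its enol, and 12 and 20 are racemic, their stereocentres being erased later.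

Step 1
Reactants: 1 2,4,6-trihydroxytoluene
Product: 2 1-(2,4,6-trihydroxy-3-methylphenyl)ethan-1-one
Conditions: AcCl (1.05 equiv), AlCl3 (3.5 equiv), CH2Cl2–MeNO2, 0 → 40 °C; aq. HCl
Reagents that add atoms: acetyl chloride, CC(=O)Cl
Why: Friedel–Crafts acylation of a phloroglucinol, in which the two free ring carbons of 1 are equivalent and the first acyl group deactivates the ring against a second one.

Step 2
Reactants: 2 1-(2,4,6-trihydroxy-3-methylphenyl)ethan-1-one
Product: 3 1-(2,6-dihydroxy-4-methoxy-3-methylphenyl)ethan-1-one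
Conditions: Me2SO4 (1.0 equiv), K2CO3 (1.0 equiv), acetone, rt → reflux
Reagents that add atoms: dimethyl sulfate, COS(=O)(=O)OC
Why: Williamson-type O-methylation under weak base should pick the hydroxyl para to the acetyl group, the most acidic one, because the two ortho hydroxyls are engaged in hydrogen bonding to the carbonyl oxygen.

Step 3
Reactants: 3 1-(2,6-dihydroxy-4-methoxy-3-methylphenyl)ethan-1-one; 4 acrylic acid
Product: 5 8-acetyl-7-hydroxy-5-methoxy-6-methylchroman-2-one
Conditions: 4 (3 equiv), Amberlyst-15, toluene, reflux, Dean–Stark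
Reagents that add atoms: none
Why: Acid-catalysed hydroarylation of acrylic acid with lactonisation (the resin-catalysed dihydrocoumarin synthesis from phenols) can take place only at the single free ring carbon, and only the neighbouring hydroxyl, not the methyl ether, can close the lactone, so one constitution results.

Step 4
Reactants: 5 8-acetyl-7-hydroxy-5-methoxy-6-methylchroman-2-one
Product: 7 benzyl 3-[3-acetyl-2,4-bis(benzyloxy)-6-methoxy-5-methylphenyl]propanoate, via trisodium salt 6 (not isolated)
Conditions: NaOH (3.1 equiv), THF–H2O, rt, evaporate to dryness; BnBr (3.5 equiv), DMF, 60 °C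
Reagents that add atoms: sodium hydroxide, [Na+].[OH-]; benzyl bromide, BrCc1ccccc1
Why: Alkylative opening of a dihydrocoumarin, in which hydroxide opens the lactone irreversibly to a carboxylate that cannot re-close and SN2 benzylation of the trianion in DMF then caps both phenoxides and the carboxylate without enolising the ketone.

Step 5
Reactants: 7 benzyl 3-[3-acetyl-2,4-bis(benzyloxy)-6-methoxy-5-methylphenyl]propanoate
Product: 8 3-[3-acetyl-2,4-bis(benzyloxy)-6-methoxy-5-methylphenyl]propanoic acid
Conditions: LiOH, THF–MeOH–H2O, 40 °C; 1 M HCl to pH 3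
Reagents that add atoms: lithium hydroxide, [Li+].[OH-]
Why: Saponification of an unhindered ester, to which the aryl benzyl ethers and the doubly ortho-substituted aryl ketone are inert.

Step 6
Reactants: 8 3-[3-acetyl-2,4-bis(benzyloxy)-6-methoxy-5-methylphenyl]propanoic acid; 9 ethoxyacetylene
Product: 12 4-[3-acetyl-2,4-bis(benzyloxy)-6-methoxy-5-methylbenzyl]-3-ethoxycyclobut-2-en-1-one (racemic), via acid chloride 10 (not isolated), via alkylketene 11 (not isolated)
Conditions: (COCl)2, DMF (cat.), CH2Cl2, 0 °C, concentrate; 9 (3 equiv, hexanes solution), Et3N (1.3 equiv, slow addition), Et2O–CH2Cl2, 0 °C → rt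
Reagents that add atoms: none
Why: Dehydrochlorination gives the monoalkylketene, which the excess electron-rich alkyne intercepts in a [2+2] cycloaddition (the ketene–ethoxyacetylene route to 3-ethoxycyclobutenones), the unsubstituted alkyne carbon bonding to the ketene carbonyl carbon; the new stereocentre forms racemic and is erased in step 7.

Step 7
Reactants: 12 4-[3-acetyl-2,4-bis(benzyloxy)-6-methoxy-5-methylbenzyl]-3-ethoxycyclobut-2-en-1-one
Product: 13 2-[3-acetyl-2,4-bis(benzyloxy)-6-methoxy-5-methylbenzyl]-3-hydroxycyclobut-2-en-1-one (enol of the cyclobutane-1,3-dione)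
Conditions: 1 M HCl, THF, rt
Reagents that add atoms: water, O
Why: Acid hydrolysis of the vinylogous ester gives the cyclobutane-1,3-dione, which settles as the enol with the more substituted double bond and thereby moves the benzyl substituent from C4 to C2 of the enone.

Step 8
Reactants: 13 2-[3-acetyl-2,4-bis(benzyloxy)-6-methoxy-5-methylbenzyl]-3-hydroxycyclobut-2-en-1-one
Product: 14 2-[3-acetyl-2,4-bis(benzyloxy)-6-methoxy-5-methylbenzyl]-3-(benzyloxy)cyclobut-2-en-1-one
Conditions: BnOH, PPh3, DIAD, THF, 0 °C → rt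
Reagents that add atoms: benzyl alcohol, OCc1ccccc1
Why: Mitsunobu O-alkylation of a strongly acidic cyclic 1,3-dione enol (as practised on tetronic acids and cyclohexane-1,3-diones) runs at or below room temperature, avoids C-alkylation and ketene-forming heat, and gives one product because the two oxygens of 13 are equivalent.

Step 9
Reactants: 15 ethyl 4-methylpentanoate
Product: 18 triisopropyl[(5-methylhex-1-yn-1-yl)oxy]silane, via dibromo enolate 16 (not isolated), via lithium ynolate 17 (not isolated)
Conditions: CH2Br2, LiTMP (TMP + n-BuLi), THF, −78 °C; n-BuLi, −78 °C → rt; TIPSOTf, −78 °C → rt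
Reagents that add atoms: dibromomethane, BrCBr; triisopropylsilyl trifluoromethanesulfonate, CC(C)[Si](OS(=O)(=O)C(F)(F)F)(C(C)C)C(C)C
Why: Kowalski homologation stopped at the ynolate stage, in which LiCHBr2 adds to the ester, dibromo enolate 16 undergoes Br/Li exchange and 1,2-shift of the isopentyl group to ynolate 17, and the bulky silyl triflate reacts at oxygen rather than at carbon.

Step 10
Reactants: 14 2-[3-acetyl-2,4-bis(benzyloxy)-6-methoxy-5-methylbenzyl]-3-(benzyloxy)cyclobut-2-en-1-one; 18 triisopropyl[(5-methylhex-1-yn-1-yl)oxy]silane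
Product: 23 1-{2,6-bis(benzyloxy)-3-[6-(benzyloxy)-4-hydroxy-3-(3-methylbutyl)-2-(triisopropylsilyloxy)benzyl]-4-methoxy-5-methylphenyl}ethan-1-one, via vinylketene 19 (not isolated), via vinylcyclobutenone 20 (not isolated), via dienylketene 21 (not isolated), via cyclohexadienone 22 (not isolated)
Conditions: 18 (2 equiv), toluene, sealed tube, 110 → 150 °C
Reagents that add atoms: none
Why: Heat opens cyclobutenone 14 in a reversible conrotatory 4π electrocyclic reaction (C1–C4 bond) to vinylketene 19, whose ketene C=C bond takes up siloxyalkyne 18 in a [2+2] cycloaddition to give vinylcyclobutenone 20, and a second 4π opening leads to dienylketene 21. Ring B closes by disrotatory 6π electrocyclisation of 21, which rejoins the former C1 and C4 as C4'–C5', and dienone 22 tautomerises irreversibly to phenol 23, so that the net change is insertion of the alkyne into the C1–C2 bond of 14. The closest known reaction is the Danheiser benzannulation of cyclobutenones with trialkylsiloxyalkynes, the standard entry to resorcinol monosilyl ethers; here the extra donor oxygen at C3 turns the product into a differentiated phloroglucinol, and thermal opening of 3-oxygenated cyclobutenones is familiar from intermediates of type 20 and from squarate-derived cyclobutenones. The selectivity required is the orientation of the [2+2] step, and polarity secures it: the alkyne carbon β to the siloxy oxygen, which carries the isopentyl chain, is the nucleophilic end and bonds to the electrophilic ketene carbonyl carbon (C3'–C4'), leaving the siloxy carbon to bond to the benzyl-bearing ketene carbon (C1'–C2'). No stereocentre remains, since the quaternary carbon of 20 becomes sp2 again on ring opening. Ring A has no free ring carbon and no free hydroxyl that could trap the ketenes, the TIPS ynol ether cannot fragment by a retro-ene path as an ethyl ynol ether would, and the excess of 18 limits acylation of 23 by 19.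

Step 11
Reactants: 23 ring B phenol from step 10
Product: 24 5-(benzyloxy)-4-[3-acetyl-2,4-bis(benzyloxy)-6-methoxy-5-methylbenzyl]-2-(3-methylbutyl)-3-(triisopropylsilyloxy)phenyl 2-methylpropanoate
Conditions: i-PrCOCl, Et3N, DMAP (cat.), CH2Cl2, 0 °C → rt
Reagents that add atoms: isobutyryl chloride, CC(C)C(=O)Cl
Why: DMAP-catalysed esterification of the only free hydroxyl places exactly one acyl equivalent next to the carbon it must reach.

Step 12
Reactants: 24 ring B isobutyrate
Product: 25 1-{4-(benzyloxy)-3-[3-acetyl-2,4-bis(benzyloxy)-6-methoxy-5-methylbenzyl]-6-hydroxy-5-(3-methylbutyl)-2... written by ring B locants: C1' CH2–ring A, C2' OTIPS, C3' isopentyl, C4' OH, C5' isobutyryl, C6' OBn}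
Conditions: BF3·OEt2 (3 equiv), ClCH2CH2Cl, rt → 45 °C; H2O–MeOH
Reagents that add atoms: none
Why: Fries rearrangement of a phloroglucinol-type aryl ester, in which the acyl group can reach only C5', the single unsubstituted ring carbon (ortho to the departing oxygen, ortho to the benzyloxy and para to the siloxy group), the chelated ortho-hydroxy ketone is the thermodynamic sink, and BF3, which has no nucleophilic halide and cleaves aryl benzyl ethers only with an added thiol or sulfide, should leave the protecting groups in place.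

Step 13
Reactants: 25 C5'-isobutyryl silyl ether
Product: 26 1-{4-(benzyloxy)-... by ring B locants: C1' CH2–ring A (dibenzyl ether), C2' OH, C3' isopentyl, C4' OH, C5' isobutyryl, C6' OBn}
Conditions: Bu4NF, AcOH (1:1), THF, 0 °C
Reagents that add atoms: none
Why: Fluoride-induced cleavage of an aryl silyl ether, driven by the Si–F bond and the good phenoxide leaving group, with acetic acid buffering the phenoxide so that the bridge is not exposed to base.

Step 14
Reactants: 26 tribenzyl ether
Product: 27 1-{3-[3-acetyl-2,4-dihydroxy-6-methoxy-5-methylbenzyl]-2,4,6-trihydroxy-5-(3-methylbutyl)phenyl}-2-methylpropan-1-one (CNP0238575.0)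
Conditions: H2 (1 atm), Pd/C, EtOAc–MeOH, rt
Reagents that add atoms: none
Why: Hydrogenolysis of the three aryl benzyl ethers under neutral conditions leaves the aryl methyl ether, the diarylmethane bridge and the two hydrogen-bonded aryl ketones untouched and releases the target.

Compound list
1 | 2,4,6-trihydroxytoluene | Cc1c(O)cc(O)cc1O | starting material
2 | 1-(2,4,6-trihydroxy-3-methylphenyl)ethan-1-one | CC(=O)c1c(O)c(C)c(O)cc1O | intermediate
3 | 1-(2,6-dihydroxy-4-methoxy-3-methylphenyl)ethan-1-one | CC(=O)c1c(O)c(C)c(OC)cc1O | intermediate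
4 | acrylic acid | C=CC(=O)O | starting material
5 | 8-acetyl-7-hydroxy-5-methoxy-6-methylchroman-2-one | CC(=O)c1c(O)c(C)c(OC)c2c1OC(=O)CC2 | intermediate
6 | trisodium 3-(3-acetyl-6-methoxy-5-methyl-2,4-dioxidophenyl)propanoate | [Na+].[Na+].[Na+].CC(=O)c1c([O-])c(C)c(OC)c(CCC(=O)[O-])c1[O-] | intermediate
7 | benzyl 3-[3-acetyl-2,4-bis(benzyloxy)-6-methoxy-5-methylphenyl]propanoate | CC(=O)c1c(OCc2ccccc2)c(C)c(OC)c(CCC(=O)OCc2ccccc2)c1OCc1ccccc1 | intermediate
8 | 3-[3-acetyl-2,4-bis(benzyloxy)-6-methoxy-5-methylphenyl]propanoic acid | CC(=O)c1c(OCc2ccccc2)c(C)c(OC)c(CCC(=O)O)c1OCc1ccccc1 | intermediate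
9 | ethoxyacetylene | CCOC#C | starting material
10 | 3-[3-acetyl-2,4-bis(benzyloxy)-6-methoxy-5-methylphenyl]propanoyl chloride | CC(=O)c1c(OCc2ccccc2)c(C)c(OC)c(CCC(=O)Cl)c1OCc1ccccc1 | intermediate
11 | 3-[3-acetyl-2,4-bis(benzyloxy)-6-methoxy-5-methylphenyl]prop-1-en-1-one (alkylketene) | CC(=O)c1c(OCc2ccccc2)c(C)c(OC)c(CC=C=O)c1OCc1ccccc1 | intermediate
12 | 4-[3-acetyl-2,4-bis(benzyloxy)-6-methoxy-5-methylbenzyl]-3-ethoxycyclobut-2-en-1-one (racemic) | CCOC1=CC(=O)C1Cc1c(OC)c(C)c(OCc2ccccc2)c(C(C)=O)c1OCc1ccccc1 | intermediate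
13 | 2-[3-acetyl-2,4-bis(benzyloxy)-6-methoxy-5-methylbenzyl]-3-hydroxycyclobut-2-en-1-one | OC1=C(Cc2c(OC)c(C)c(OCc3ccccc3)c(C(C)=O)c2OCc2ccccc2)C(=O)C1 | intermediate
14 | 2-[3-acetyl-2,4-bis(benzyloxy)-6-methoxy-5-methylbenzyl]-3-(benzyloxy)cyclobut-2-en-1-one | O=C1CC(OCc2ccccc2)=C1Cc1c(OC)c(C)c(OCc2ccccc2)c(C(C)=O)c1OCc1ccccc1 | intermediate
15 | ethyl 4-methylpentanoate | CCOC(=O)CCC(C)C | starting material
16 | lithium 1,1-dibromo-5-methylhex-1-en-2-olate | [Li+].[O-]C(CCC(C)C)=C(Br)Br | intermediate
17 | lithium 5-methylhex-1-yn-1-olate | [Li+].[O-]C#CCCC(C)C | intermediate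
18 | triisopropyl[(5-methylhex-1-yn-1-yl)oxy]silane | CC(C)CCC#CO[Si](C(C)C)(C(C)C)C(C)C | intermediate
19 | 2-[3-acetyl-2,4-bis(benzyloxy)-6-methoxy-5-methylbenzyl]-3-(benzyloxy)buta-1,3-dien-1-one | O=C=C(Cc1c(OC)c(C)c(OCc2ccccc2)c(C(C)=O)c1OCc1ccccc1)C(=C)OCc1ccccc1 | intermediate
20 | 4-[3-acetyl-2,4-bis(benzyloxy)-6-methoxy-5-methylbenzyl]-4-[1-(benzyloxy)ethenyl]-2-(3-methylbutyl)-3-(triisopropylsilyloxy)cyclobut-2-en-1-one (racemic) | O=C4C(CCC(C)C)=C(O[Si](C(C)C)(C(C)C)C(C)C)C4(Cc1c(OC)c(C)c(OCc2ccccc2)c(C(C)=O)c1OCc1ccccc1)C(=C)OCc1ccccc1 | intermediate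
21 | (3E)-4-[3-acetyl-2,4-bis(benzyloxy)-6-methoxy-5-methylbenzyl]-5-(benzyloxy)-2-(3-methylbutyl)-3-(triisopropylsilyloxy)hexa-1,3,5-trien-1-one | O=C=C(CCC(C)C)/C(O[Si](C(C)C)(C(C)C)C(C)C)=C(/Cc1c(OC)c(C)c(OCc2ccccc2)c(C(C)=O)c1OCc1ccccc1)C(=C)OCc1ccccc1 | intermediate
22 | 4-[3-acetyl-2,4-bis(benzyloxy)-6-methoxy-5-methylbenzyl]-5-(benzyloxy)-2-(3-methylbutyl)-3-(triisopropylsilyloxy)cyclohexa-2,4-dien-1-one | O=C1CC(OCc2ccccc2)=C(Cc2c(OC)c(C)c(OCc3ccccc3)c(C(C)=O)c2OCc2ccccc2)C(O[Si](C(C)C)(C(C)C)C(C)C)=C1CCC(C)C | intermediate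
23 | 1-{2,6-bis(benzyloxy)-3-[6-(benzyloxy)-4-hydroxy-3-(3-methylbutyl)-2-(triisopropylsilyloxy)benzyl]-4-methoxy-5-methylphenyl}ethan-1-one | Oc1cc(OCc2ccccc2)c(Cc2c(OC)c(C)c(OCc3ccccc3)c(C(C)=O)c2OCc2ccccc2)c(O[Si](C(C)C)(C(C)C)C(C)C)c1CCC(C)C | intermediate
24 | C4'-O-isobutyrate of 23 | CC(C)C(=O)Oc1cc(OCc2ccccc2)c(Cc2c(OC)c(C)c(OCc3ccccc3)c(C(C)=O)c2OCc2ccccc2)c(O[Si](C(C)C)(C(C)C)C(C)C)c1CCC(C)C | intermediate
25 | C5'-isobutyryl derivative of 23 (C4' OH free, C2' OTIPS, C6' OBn, ring A dibenzyl ether) | CC(C)C(=O)c1c(O)c(CCC(C)C)c(O[Si](C(C)C)(C(C)C)C(C)C)c(Cc2c(OC)c(C)c(OCc3ccccc3)c(C(C)=O)c2OCc2ccccc2)c1OCc1ccccc1 | intermediate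
26 | desilylated 25 (C2' and C4' OH free, C6' OBn, ring A dibenzyl ether) | CC(C)C(=O)c1c(O)c(CCC(C)C)c(O)c(Cc2c(OC)c(C)c(OCc3ccccc3)c(C(C)=O)c2OCc2ccccc2)c1OCc1ccccc1 | intermediate
27 | 1-{3-[3-acetyl-2,4-dihydroxy-6-methoxy-5-methylbenzyl]-2,4,6-trihydroxy-5-(3-methylbutyl)phenyl}-2-methylpropan-1-one | COc1c(C)c(O)c(C(C)=O)c(O)c1Cc1c(O)c(CCC(C)C)c(O)c(C(=O)C(C)C)c1O | target

Total step count: 14. Longest linear sequence: 13 (steps 1–8 and 10–14). Step 9 is the convergent branch.

Steps most likely to fail

Risk 1, step 10. The donor oxygen at C3 stabilises the cyclobutenone as a vinylogous ester, so the first ring opening may need temperatures at which other processes compete. The vinylketene may dimerise or acylate the product phenol, and the bulky benzyl group on the ketene carbon slows the [2+2] addition.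
The fallback gives up ring construction for a classical methylene-bridge coupling. It sets out from acetophenone 3 and comes back at target 27.
- A Mannich reaction (aqueous HCHO, Me2NH, EtOH) at the one free ring carbon of 3 should give the dimethylaminomethyl acetophenone F1.
- Separately, commercial phloroglucinol is acylated (i-PrCOCl, AlCl3) to phlorisobutyrophenone F2.
- F2 is C-prenylated (prenyl bromide, aqueous KOH) to the monoprenyl ketone F3, which is hydrogenated (H2, Pd/C) to the isopentyl ketone F4.
- Heating F1 with F4 in dioxane expels the amine, and the ortho-quinone methide of ring A is captured by the single free ring carbon of F4, which gives 27 directly.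

Risk 2, step 12. The Lewis acid may trigger ipso attack on ring B with scission of the CH2 bridge, loss of benzyl or silyl groups, or intermolecular acyl transfer before the ortho shift occurs.
The fallback avoids acid and builds the ketone by carbonyl addition. It sets out from phenol 23, bypasses 24 and comes back at 25.
- Magnesium-mediated ortho-formylation (MgCl2, Et3N, paraformaldehyde, MeCN, reflux; Casnati–Skattebøl) should give the C5' salicylaldehyde F5.
- Excess i-PrMgCl (THF, −78 → 0 °C) adds to the aldehyde to give the racemic benzylic alcohol F6. The ring A ketone is shielded by its two ortho benzyloxy groups, and at worst it is enolised and returned on work-up.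
- Oxidation with MnO2 or Dess–Martin periodinane then gives 25.

Risk 3, step 3. The acetyl group lowers the nucleophilicity of the ring, so hydroarylation may be outrun by polymerisation of acrylic acid or diverted into C-acylation followed by oxa-Michael closure.
The fallback replaces the conjugate addition by olefination of an aldehyde. It sets out from 3 and comes back at 5.
- Vilsmeier–Haack formylation (POCl3, DMF) at the free ring carbon should give the benzaldehyde F7.
- A Wittig reaction with Ph3P=CHCO2Et (toluene, reflux) gives the (E)-cinnamate F8.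
- Hydrogenation (H2, Pd/C, EtOAc) gives the dihydrocinnamate F9.
- A catalytic amount of TsOH in refluxing toluene lactonises F9 to 5.

Further compounds
F1 | step 10 | 1-{3-[(dimethylamino)methyl]-2,6-dihydroxy-4-methoxy-5-methylphenyl}ethan-1-one | CC(=O)c1c(O)c(C)c(OC)c(CN(C)C)c1O
F2 | step 10 | 2-methyl-1-(2,4,6-trihydroxyphenyl)propan-1-one | CC(C)C(=O)c1c(O)cc(O)cc1O
F3 | step 10 | 2-methyl-1-[2,4,6-trihydroxy-3-(3-methylbut-2-en-1-yl)phenyl]propan-1-one | CC(C)=CCc1c(O)cc(O)c(C(=O)C(C)C)c1O
F4 | step 10 | 2-methyl-1-[2,4,6-trihydroxy-3-(3-methylbutyl)phenyl]propan-1-one | CC(C)CCc1c(O)cc(O)c(C(=O)C(C)C)c1O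
F5 | step 12 | C5'-formyl derivative of 23 | O=Cc1c(O)c(CCC(C)C)c(O[Si](C(C)C)(C(C)C)C(C)C)c(Cc2c(OC)c(C)c(OCc3ccccc3)c(C(C)=O)c2OCc2ccccc2)c1OCc1ccccc1
F6 | step 12 | C5'-(1-hydroxy-2-methylpropyl) derivative of 23 (racemic) | CC(C)C(O)c1c(O)c(CCC(C)C)c(O[Si](C(C)C)(C(C)C)C(C)C)c(Cc2c(OC)c(C)c(OCc3ccccc3)c(C(C)=O)c2OCc2ccccc2)c1OCc1ccccc1
F7 | step 3 | 3-acetyl-2,4-dihydroxy-6-methoxy-5-methylbenzaldehyde | CC(=O)c1c(O)c(C)c(OC)c(C=O)c1O
F8 | step 3 | ethyl (E)-3-(3-acetyl-2,4-dihydroxy-6-methoxy-5-methylphenyl)prop-2-enoate | CCOC(=O)/C=C/c1c(OC)c(C)c(O)c(C(C)=O)c1O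
F9 | step 3 | ethyl 3-(3-acetyl-2,4-dihydroxy-6-methoxy-5-methylphenyl)propanoate | CCOC(=O)CCc1c(OC)c(C)c(O)c(C(C)=O)c1O
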